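The readings were generated by integration with made-up constants.

Target is the small part of what leaves the solid, so I looked at how the lost solid splits. In the noon run, at 2.50 min, target was 8.1 % while the solid substrate had lost 32.2 %.

| flask | solid substrate | second substrate | free catalyst | remark |
|---|---|---|---|---|
| noon | 2 M | 1 M | 200 mM | run made earlier |
| winter | 2 M | 1 M | 450 mM | run made earlier |
| flask | 2.0 M | 1.00 M | 300 mM |  |

| run | time / min | target / % | solid substrate / % |
|---|---|---|---|
| noon | 0.333 | 2.1 | 91.7 |
| noon | 0.667 | 1.7 | 87.5 |
| noon | 1.00 | 2.5 | 85.8 |
| noon | 1.33 | 4.8 | 80.1 |
| noon | 1.50 | 2.8 | 78.6 |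
| noon | 2.00 | 5.9 | 71.9 |
| noon | 2.50 | 8.1 | 67.8 |
| winter | 0.200 | 0 | 94.7 |
| winter | 0.333 | 0.6 | 92.5 |
| winter | 0.417 | 2.2 | 89.5 |
| winter | 0.667 | 3.0 | 87.3 |
| winter | 1.00 | 5.8 | 81.3 |
| winter | 1.50 | 8.4 | 74.5 |
| winter | 2.50 | 19.1 | 58.7 |

(each reading ± 1 percentage point)

1. apparent order in second substrate when 30 % of the solid substrate are converted (what has only dissolved counts as not reacted) (percent change of the rate of making target for one percent more second substrate charged)
2. apparent order in free catalyst when 30 % of the solid substrate are converted (what has only dissolved counts as not reacted) (percent change of the rate of making target for one percent more free catalyst charged)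
3. factor on the rate of making target when 30 % of the solid substrate are converted (what has only dissolved counts as not reacted) if free catalyst is charged twice over

- solid, in amounts per volume of the solution: solid substrate
- at the start none of the solid substrate is in solution
- what has only dissolved of solid substrate counts as not reacted
- no earlier run changes the charge of second substrate; that part of a forecast is a guess

I called the split odds target divided by the rest of the solid lost, dissolved and unreacted material included: 0.336 at noon and 0.860 in the winter run at the same time. Scaling noon by catalyst gives 0.756 for winter, near that reading, so I took the odds as proportional to catalyst. Averaged over both runs, the flask gets 0.539. At a fixed rate of solid loss, target's share is O/(1+O) and its order in catalyst is 1/(1+O), here 0.650.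

One number wasn't enough, though: solid loss itself was faster in winter, with exponent 0.307. Adding that, I reckoned an order of 0.957 and a doubling factor of 1.94. No run varied second substrate, so the odds say nothing about it.

The forecast, different from mine, gave 0.75 and 1.65, and 2.1 (1.1 to 2.7) for second substrate, taken as “first order in second substrate (a guess)”.

    starting material + free catalyst ⇌ catalyst intermediate A (K = 0.300 /M, k = 0.310 /M/s)
    catalyst intermediate A → free catalyst + target (k = 0.230 /s)
    second substrate + free catalyst ⇌ catalyst intermediate B (K = 2.60 /M, k = 0.240 /M/s)
    catalyst intermediate B → free catalyst + second product (k = 0.290 /s)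
    solid substrate ⇌ starting material, rate k5*(cs5 - [starting material]) while solid is left; crystals form when [starting material] > cs5 (solubility = 0.180 M, k = 0.0710 /s)
    starting material → uncatalysed product (k = 0.0200 /s)

The flask gave −6.8 × 10⁻⁴ for second substrate, 0.85 for catalyst and a factor of 1.74. While second substrate lasted, catalyst intermediate B held 24.5 % of the catalyst at 0.300 min, and second substrate was down to 1.72 % of its charge by 1.50 min, with free catalyst at 96.0 %. After that the solid went on dissolving and starting material fed target and uncatalysed product, 15.8 % against 20.4 % at 3.00 min, when the odds carried as 0.539 stood at 0.591.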